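Plan
Target: a (2S)-7-hydroxy-5-methoxyflavanone (rings A, C and B) whose ring B carbon C3' is bonded to C6'' of an apigenin unit. C2 is the only stereocentre.
Enabling feature: C2 carries the ring oxygen O1 and lies beta to the C4 ketone of ring C, so O1–C2 is the bond of an oxa-Michael addition of the ring A phenol. A temporary tert-butyl ester on C3 activates the acceptor twice over and gives a catalyst two carbonyl groups to hold.
Cuts, in retrosynthetic order: five O–benzyl bonds; C3–CO2tBu (decarboxylation); O1–C2 (ring C); C2=C3 (Knoevenagel); C3'–C6'' (Suzuki–Miyaura); C3–ester carbon (C-acylation of the ring A acetophenone).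
Forward: three short branches give the ring A beta-keto ester, the ring B boronate-aldehyde and 6-iodoapigenin tribenzyl ether (its three rings are bought with apigenin). Ring B is joined to the flavone and then to ring A, and ring C, the only ring built, closes last.
Stereochemistry: a cinchona-derived bifunctional thiourea sets C2 during the ring closure, and C3 is transient and erased. Every later step is acidic or neutral, so C2 cannot open by base-induced retro-addition.
Benzyl ethers are used throughout because they survive the hot acid of the decarboxylation and leave by neutral hydrogenolysis without touching the 5-methoxy group.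

Key step: step 11

Assumption: the catalyst, quinidine- or quinine-derived, is taken to be the one that delivers the 2S series. The sense of induction is to be confirmed on a small batch.
Assumption: the C3'–C6'' axis (three oxygen substituents and one hydrogen in the ortho positions) is taken to rotate at room temperature and is not counted as a stereo-element, in line with the target SMILES.
Assumption: the alkylidene precursor of the key step is drawn without alkene geometry, because the condensation that makes it is under thermodynamic control and may deliver both isomers.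

Step 1
Reactants: 1 2,4,6-trihydroxyacetophenone
Product: 2 1-[4-(benzyloxy)-2,6-dihydroxyphenyl]ethanone
Conditions: BnBr (1.0 equiv), K2CO3 (1.1 equiv), DMF, 0 °C to rt
Reagents that add atoms: benzyl bromide, BrCc1ccccc1
Why: Williamson etherification, in which the 4-OH (para to the acetyl group, most acidic, unhindered) should react first with one equivalent of halide because the two ortho hydroxyls are engaged with the carbonyl oxygen and flanked by the acetyl group.

Step 2
Reactants: 2 1-[4-(benzyloxy)-2,6-dihydroxyphenyl]ethanone
Product: 3 1-[4-(benzyloxy)-2-hydroxy-6-methoxyphenyl]ethanone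
Conditions: Me2SO4 (1.0 equiv), K2CO3 (1.1 equiv), acetone, reflux
Reagents that add atoms: dimethyl sulfate, COS(=O)(=O)OC
Why: Williamson O-methylation of two equivalent ortho hydroxyls, which should stop at the monoether because the remaining OH is then locked in a strong six-membered hydrogen bond to the ketone.

Step 3
Reactants: 3 1-[4-(benzyloxy)-2-hydroxy-6-methoxyphenyl]ethanone; 4 di-tert-butyl dicarbonate
Product: 5 tert-butyl 3-[4-(benzyloxy)-2-hydroxy-6-methoxyphenyl]-3-oxopropanoate
Conditions: LiN(SiMe3)2 (3.2 equiv), THF, −78 °C; 4 (1.1 equiv), −78 to −30 °C; AcOH quench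
Reagents that add atoms: di-tert-butyl dicarbonate (compound 4), CC(C)(C)OC(=O)OC(=O)OC(C)(C)C
Why: Claisen-type C-acylation of a phenoxide-enolate dianion, whose carbon terminus is the more reactive nucleophile at low temperature, while the extra base stores the product as its stabilised enolate and thereby blocks lactonisation to the 4-hydroxycoumarin.

Step 4
Reactants: 6 3-bromo-4-hydroxybenzaldehyde
Product: 7 4-(benzyloxy)-3-bromobenzaldehyde
Conditions: BnBr (1.1 equiv), K2CO3 (1.5 equiv), DMF, rt
Reagents that add atoms: benzyl bromide, BrCc1ccccc1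
Why: Williamson etherification of an acidic phenol (para-formyl, ortho-bromo) that has no competing nucleophilic site.

Step 5
Reactants: 7 4-(benzyloxy)-3-bromobenzaldehyde
Product: 8 4-(benzyloxy)-3-(4,4,5,5-tetramethyl-1,3,2-dioxaborolan-2-yl)benzaldehyde
Conditions: B2pin2 (1.2 equiv), PdCl2(dppf) (3 mol%), KOAc (3 equiv), 1,4-dioxane, 90 °C
Reagents that add atoms: bis(pinacolato)diboron, CC1(C)OB(OC1(C)C)B1OC(C)(C)C(C)(C)O1
Why: Miyaura borylation, which tolerates the aldehyde and the benzyl ether and uses a base (acetate) too weak to start homocoupling of the new boronate with unreacted bromide.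

Step 6
Reactants: 9 apigenin
Product: 10 7,4'-di-O-benzylapigenin, i.e. 7-(benzyloxy)-2-[4-(benzyloxy)phenyl]-5-hydroxy-4H-chromen-4-one
Conditions: BnBr (2.2 equiv), K2CO3 (2.5 equiv), DMF, rt
Reagents that add atoms: benzyl bromide, BrCc1ccccc1
Why: Williamson etherification of the two acidic, unhindered phenols at C7 and C4', while the 5-OH stays free because it is hydrogen-bonded to the C4 carbonyl and needs forcing conditions.

Step 7
Reactants: 10 7,4'-di-O-benzylapigenin
Product: 11 7,4'-di-O-benzyl-6-iodoapigenin, i.e. 7-(benzyloxy)-2-[4-(benzyloxy)phenyl]-5-hydroxy-6-iodo-4H-chromen-4-one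
Conditions: BnMe3N·ICl2 (1.05 equiv), CaCO3 (2 equiv), CH2Cl2–MeOH, rt
Reagents that add atoms: benzyltrimethylammonium dichloroiodate, C[N+](C)(C)Cc1ccccc1.Cl[I-]Cl
Why: Electrophilic aromatic iodination, in which iodine should enter at C6 because a free chelated 5-OH next to a 7-O-alkyl group activates its own ortho carbon most strongly (C8 is preferred only once O5 is alkylated), with CaCO3 taking up the HCl.

Step 8
Reactants: 11 7,4'-di-O-benzyl-6-iodoapigenin
Product: 12 5,7,4'-tri-O-benzyl-6-iodoapigenin, i.e. 5,7-bis(benzyloxy)-2-[4-(benzyloxy)phenyl]-6-iodo-4H-chromen-4-one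
Conditions: BnBr (1.5 equiv), K2CO3 (3 equiv), DMF, 65 °C
Reagents that add atoms: benzyl bromide, BrCc1ccccc1
Why: Williamson etherification under forcing conditions, where heat and excess base break the hydrogen bond of the 5-OH and the aryl iodide is inert to carbonate.

Step 9
Reactants: 12 5,7,4'-tri-O-benzyl-6-iodoapigenin; 8 4-(benzyloxy)-3-(4,4,5,5-tetramethyl-1,3,2-dioxaborolan-2-yl)benzaldehyde
Product: 13 4-(benzyloxy)-3-{5,7-bis(benzyloxy)-2-[4-(benzyloxy)phenyl]-4-oxo-4H-chromen-6-yl}benzaldehyde
Conditions: Pd(OAc)2 (5 mol%), SPhos (10 mol%), K3PO4 (3 equiv), toluene–H2O (10:1), 90 °C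
Reagents that add atoms: none
Why: Suzuki–Miyaura coupling to a tri-ortho-substituted biaryl, with boron placed on the partner that has one ortho oxygen (a 2,6-dialkoxyaryl boronate would protodeboronate readily), the reactive iodide placed on the hindered flavone, and a bulky electron-rich biaryl phosphine made for such congested couplings.

Step 10
Reactants: 5 tert-butyl 3-[4-(benzyloxy)-2-hydroxy-6-methoxyphenyl]-3-oxopropanoate; 13 biaryl aldehyde
Product: 14 tert-butyl 2-[4-(benzyloxy)-2-hydroxy-6-methoxybenzoyl]-3-(4-(benzyloxy)-3-{5,7-bis(benzyloxy)-2-[4-(benzyloxy)phenyl]-4-oxo-4H-chromen-6-yl}phenyl)prop-2-enoate (alkene isomers; no stereocentre)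
Conditions: piperidine (20 mol%), AcOH (20 mol%), 4 Å molecular sieves, toluene, rt; rapid chromatography
Reagents that add atoms: none
Why: Knoevenagel condensation, in which piperidinium acetate activates the non-enolisable aldehyde as its iminium ion for attack by the enol of 5, and the bulky tert-butyl ester and the hydrogen-bonded phenol should keep ring closure slow enough at room temperature for 14 to be isolated.

Step 11
Reactants: 14 alkylidene beta-keto ester
Product: 15 tert-butyl (2S)-7-(benzyloxy)-2-(4-(benzyloxy)-3-{5,7-bis(benzyloxy)-2-[4-(benzyloxy)phenyl]-4-oxo-4H-chromen-6-yl}phenyl)-5-methoxy-4-oxochromane-3-carboxylate (C3 labile: epimers in equilibrium through the enol)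
Conditions: 1-[3,5-bis(trifluoromethyl)phenyl]-3-(6'-methoxycinchonan-9-yl)thiourea (10–20 mol%; 9-epi-quinidine or 9-epi-quinine series, pseudo-enantiomer chosen for 2S), toluene (0.05 M), −25 °C; cold aqueous citric acid wash; used without chromatography
Reagents that add atoms: none
Why: The two thiourea N–H bonds clamp the ketone and ester carbonyls of the alkylidene 1,3-dicarbonyl unit while the quinuclidine nitrogen takes up the proton of the ring A phenol, so the oxygen adds to the benzylidene carbon within one organised assembly and the resulting enolate is protonated at C3. The closest known reaction type is the bifunctional cinchona-thiourea-catalysed intramolecular oxa-Michael addition of 2-hydroxyaryl alkylidene beta-keto esters to 3-carboxylated flavanones, applied here to a larger aldehyde component. Ring C closes in the 6-endo-trig mode with formation of O1–C2. C2 is controlled by the catalyst, which exposes one face of the benzylidene carbon to the tethered oxygen, whereas C3 is an acidic beta-keto ester centre that settles thermodynamically (presumably trans to the aryl group) and is deleted in step 12. The step needs the catalysed path to outrun racemic background closure and needs one nucleophile and one acceptor: the tert-butyl ester, the hydrogen bond of the phenol to the ketone and the low temperature hold back uncatalysed closure and lactonisation, all five other phenols are benzylated, and the flavone C2''=C3'' bond is a vinylogous ester far less electrophilic than the doubly activated alkene. Both alkene isomers can reach the same closure because the oxygen attacks the pi face of the benzylidene carbon, and if they differed in selectivity the major isomer would be used alone after chromatography.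

Step 12
Reactants: 15 (2S)-3-tert-butoxycarbonyl flavanone
Product: 17 (2S)-7-(benzyloxy)-2-(4-(benzyloxy)-3-{5,7-bis(benzyloxy)-2-[4-(benzyloxy)phenyl]-4-oxo-4H-chromen-6-yl}phenyl)-5-methoxychroman-4-one, via beta-keto acid 16 (not isolated)
Conditions: p-TsOH·H2O (0.5 equiv), toluene, 80 °C
Reagents that add atoms: none
Why: Acid-catalysed tert-butyl ester cleavage (loss of isobutene) followed by thermal decarboxylation of the beta-keto acid, which erases C3 and should keep C2 because without base the C3 enolate needed for retro-oxa-Michael opening never forms, while the aryl benzyl ethers and the flavone tolerate the sulfonic acid (partial loss of the peri 5''-O-benzyl group would be harmless, since step 13 removes it anyway).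

Step 13
Reactants: 17 (2S)-penta-O-benzyl flavanone
Product: 18 (2S)-7-hydroxy-2-{4-hydroxy-3-[5,7-dihydroxy-2-(4-hydroxyphenyl)-4-oxo-4H-chromen-6-yl]phenyl}-5-methoxychroman-4-one (CNP0332590.1)
Conditions: H2 (1 atm), 10% Pd/C, THF–MeOH, rt; filtration through Celite, evaporation below 30 °C
Reagents that add atoms: none
Why: Catalytic hydrogenolysis of the five aryl benzyl ethers under neutral conditions, which should leave the aryl methyl ether, the C4 ketone, the cyclic C2–O1 bond and the flavone C2''=C3'' bond untouched if stopped at the calculated hydrogen uptake, with no acid or base present to racemise C2.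

Compound list
1 | 2,4,6-trihydroxyacetophenone | CC(=O)c1c(O)cc(O)cc1O | starting material
2 | 1-[4-(benzyloxy)-2,6-dihydroxyphenyl]ethanone | CC(=O)c1c(O)cc(OCc2ccccc2)cc1O | intermediate
3 | 1-[4-(benzyloxy)-2-hydroxy-6-methoxyphenyl]ethanone | COc1cc(OCc2ccccc2)cc(O)c1C(C)=O | intermediate
4 | di-tert-butyl dicarbonate | CC(C)(C)OC(=O)OC(=O)OC(C)(C)C | starting material
5 | tert-butyl 3-[4-(benzyloxy)-2-hydroxy-6-methoxyphenyl]-3-oxopropanoate | COc1cc(OCc2ccccc2)cc(O)c1C(=O)CC(=O)OC(C)(C)C | intermediate
6 | 3-bromo-4-hydroxybenzaldehyde | O=Cc1ccc(O)c(Br)c1 | starting material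
7 | 4-(benzyloxy)-3-bromobenzaldehyde | O=Cc1ccc(OCc2ccccc2)c(Br)c1 | intermediate
8 | 4-(benzyloxy)-3-(4,4,5,5-tetramethyl-1,3,2-dioxaborolan-2-yl)benzaldehyde | O=Cc1ccc(OCc2ccccc2)c(B2OC(C)(C)C(C)(C)O2)c1 | intermediate
9 | apigenin | O=c1cc(-c2ccc(O)cc2)oc2cc(O)cc(O)c12 | starting material
10 | 7,4'-di-O-benzylapigenin | O=c1cc(-c2ccc(OCc3ccccc3)cc2)oc2cc(OCc3ccccc3)cc(O)c12 | intermediate
11 | 7,4'-di-O-benzyl-6-iodoapigenin | O=c1cc(-c2ccc(OCc3ccccc3)cc2)oc2cc(OCc3ccccc3)c(I)c(O)c12 | intermediate
12 | 5,7,4'-tri-O-benzyl-6-iodoapigenin | O=c1cc(-c2ccc(OCc3ccccc3)cc2)oc2cc(OCc3ccccc3)c(I)c(OCc3ccccc3)c12 | intermediate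
13 | 4-(benzyloxy)-3-{5,7-bis(benzyloxy)-2-[4-(benzyloxy)phenyl]-4-oxo-4H-chromen-6-yl}benzaldehyde | O=Cc1ccc(OCc2ccccc2)c(-c2c(OCc3ccccc3)cc3oc(-c4ccc(OCc5ccccc5)cc4)cc(=O)c3c2OCc2ccccc2)c1 | intermediate
14 | tert-butyl alkylidene beta-keto ester, free ring A phenol, penta-O-benzyl, alkene isomers | COc1cc(OCc2ccccc2)cc(O)c1C(=O)C(C(=O)OC(C)(C)C)=Cc1ccc(OCc2ccccc2)c(-c2c(OCc3ccccc3)cc3oc(-c4ccc(OCc5ccccc5)cc4)cc(=O)c3c2OCc2ccccc2)c1 | intermediate
15 | (2S)-3-tert-butoxycarbonyl penta-O-benzyl flavanone, C3 unspecified | COc1cc(OCc2ccccc2)cc2c1C(=O)C(C(=O)OC(C)(C)C)[C@@H](c1ccc(OCc3ccccc3)c(-c3c(OCc4ccccc4)cc4oc(-c5ccc(OCc6ccccc6)cc5)cc(=O)c4c3OCc3ccccc3)c1)O2 | intermediate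
16 | (2S)-3-carboxy penta-O-benzyl flavanone (beta-keto acid), C3 unspecified | COc1cc(OCc2ccccc2)cc2c1C(=O)C(C(=O)O)[C@@H](c1ccc(OCc3ccccc3)c(-c3c(OCc4ccccc4)cc4oc(-c5ccc(OCc6ccccc6)cc5)cc(=O)c4c3OCc3ccccc3)c1)O2 | intermediate
17 | (2S)-penta-O-benzyl flavanone | COc1cc(OCc2ccccc2)cc2c1C(=O)C[C@@H](c1ccc(OCc3ccccc3)c(-c3c(OCc4ccccc4)cc4oc(-c5ccc(OCc6ccccc6)cc5)cc(=O)c4c3OCc3ccccc3)c1)O2 | intermediate
18 | CNP0332590.1, (2S)-7-hydroxy-2-{4-hydroxy-3-[5,7-dihydroxy-2-(4-hydroxyphenyl)-4-oxo-4H-chromen-6-yl]phenyl}-5-methoxychroman-4-one | COc1cc(O)cc2c1C(=O)C[C@@H](c1ccc(O)c(-c3c(O)cc4oc(-c5ccc(O)cc5)cc(=O)c4c3O)c1)O2 | target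

Total step count: 13.
Longest linear sequence: 8 steps (apigenin branch, steps 6 to 13).

Steps most likely to fail

Step 11: loss of enantiocontrol.
- What may go wrong: the uncatalysed closure may compete, because the methoxy group ortho to the ketone twists the aryl ketone and favours the closed form. The electron-rich 4-benzyloxyphenyl group at C2 also eases reversible opening while the amine is present.
- Fallback: a kinetic resolution by asymmetric transfer hydrogenation, a known route to enantiopure flavanones. It sets out from 17 of insufficient enantiomeric purity, as delivered by steps 11 and 12, and comes back to the route at 17.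
- With RuCl[(R,R)-TsDPEN](p-cymene) in HCO2H–Et3N and EtOAc at room temperature, hydride transfer to the C4 ketone should be fast only for the 2R enantiomer. In that enantiomer the catalyst's preference for the 4R carbinol matches axial attack on the half-chair bearing an equatorial aryl group.
- This converts the unwanted enantiomer into the cis alcohol (2R,4R)-penta-O-benzyl flavan-4-ol F1. The unreacted, less polar (2S)-17 is separated by chromatography and taken into step 13. The flavone carbonyl, a vinylogous ester, should not be reduced.

Step 10: premature amine-promoted closure of ring C during the condensation.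
- What may go wrong: racemic material would form before the chiral catalyst is present, and the slow condensation of a bulky, electron-rich aldehyde makes this worse.
- Fallback: masking the nucleophile. It sets out from 5 and comes back at 14.
- Silylation of the phenol (TBSCl, imidazole, DMF, rt) should give tert-butyl 3-[4-(benzyloxy)-2-(tert-butyldimethylsilyloxy)-6-methoxyphenyl]-3-oxopropanoate F2.
- The piperidinium acetate condensation with 13 can then be warmed without risk of closure and should give the O-silyl alkylidene beta-keto ester F3.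
- HF·pyridine in THF at 0 °C releases the phenol on the acidic side, where no phenoxide is formed. Benzyl ethers and the tert-butyl ester are stable to it, and the product is 14 for immediate use in step 11.

Step 9: stalling of the cross-coupling at an iodide flanked by two benzyloxy groups.
- What may go wrong: protodeboronation of the boronate and reductive loss of iodine would take over.
- Fallback: inverting the order of protection and coupling, so that the iodide carries only one bulky ortho group. It sets out from 11 (with 8) and comes back at 13.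
- Suzuki–Miyaura coupling of the 5-hydroxy iodide 11 with 8 (Pd(OAc)2, SPhos, K3PO4, 1,4-dioxane–H2O, 80 °C) should give 4-(benzyloxy)-3-{7-(benzyloxy)-2-[4-(benzyloxy)phenyl]-5-hydroxy-4-oxo-4H-chromen-6-yl}benzaldehyde F4.
- The chelated 5''-OH of F4 is then benzylated (BnBr, Cs2CO3, DMF, 65 °C) to give 13.

Further compounds
F1 | step 11 | (2R,4R)-penta-O-benzyl flavan-4-ol (cis) | COc1cc(OCc2ccccc2)cc2c1[C@H](O)C[C@H](c1ccc(OCc3ccccc3)c(-c3c(OCc4ccccc4)cc4oc(-c5ccc(OCc6ccccc6)cc5)cc(=O)c4c3OCc3ccccc3)c1)O2
F2 | step 10 | tert-butyl 3-[4-(benzyloxy)-2-(tert-butyldimethylsilyloxy)-6-methoxyphenyl]-3-oxopropanoate | COc1cc(OCc2ccccc2)cc(O[Si](C)(C)C(C)(C)C)c1C(=O)CC(=O)OC(C)(C)C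
F3 | step 10 | O-silyl alkylidene beta-keto ester (alkene isomers) | COc1cc(OCc2ccccc2)cc(O[Si](C)(C)C(C)(C)C)c1C(=O)C(C(=O)OC(C)(C)C)=Cc1ccc(OCc2ccccc2)c(-c2c(OCc3ccccc3)cc3oc(-c4ccc(OCc5ccccc5)cc4)cc(=O)c3c2OCc2ccccc2)c1
F4 | step 9 | 4-(benzyloxy)-3-{7-(benzyloxy)-2-[4-(benzyloxy)phenyl]-5-hydroxy-4-oxo-4H-chromen-6-yl}benzaldehyde | O=Cc1ccc(OCc2ccccc2)c(-c2c(OCc3ccccc3)cc3oc(-c4ccc(OCc5ccccc5)cc4)cc(=O)c3c2O)c1
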